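**Retrosynthetic overview**
- Structural feature: the only ring is a 1H-pyrrole with hydrogen on C4 and C5, the n-C23 chain on C3 and the formyl carbon on the neighbouring C2. Formylating a 3-alkylpyrrole would have to choose between C2 and C5, so the 2,3-pattern is built into an acyclic precursor instead.
- The C2 aldehyde is traced back through the carbinol to a C2 ethyl ester, the group that also acidifies the carbon used in the ring closure.
- Key disconnection C2–C3: intramolecular aldol condensation of a glycinate enaminone, with glycine supplying N1, C2 and the formyl carbon.
- N1–C5 comes from aza-Michael addition of glycine ethyl ester to hexacos-1-yn-3-one. C3–C4 comes from ethynylmagnesium bromide and the Weinreb amide of tetracosanoic acid, whose carboxyl carbon becomes C3.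
- Order of bond formation: C3–C4, then N1–C5, then the single ring closure at C2–C3, then adjustment of the ester to the aldehyde.

Key step: step 5

Remark: the side chain is taken as the unbranched n-tricosyl group written in the SMILES, and the target has no stereocentre. The waxy C24-derived intermediates dissolve poorly in cold polar media, so THF-rich or gently warmed solvents are specified.

**Step 1**
Reactants: 1 tetracosanoic acid (lignoceric acid)
Product: 2 tetracosanoyl chloride
Conditions: (COCl)2 (1.5 equiv), DMF (cat.), CH2Cl2, 0 → 35 °C; evaporate, use crude
Reagents that add atoms: oxalyl chloride, O=C(Cl)C(=O)Cl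
Why: Acid chloride formation through the catalytic Vilsmeier-type chloroiminium species is mild, gives only gaseous by-products, and the saturated chain offers no competing site.

**Step 2**
Reactants: 2 tetracosanoyl chloride
Product: 3 N-methoxy-N-methyltetracosanamide
Conditions: MeNH(OMe)·HCl (1.2 equiv), pyridine (2.5 equiv), CH2Cl2, 0 → 30 °C
Reagents that add atoms: N,O-dimethylhydroxylamine hydrochloride, Cl.CNOC
Why: Nucleophilic acyl substitution (Weinreb amide synthesis) of the reactive acid chloride by the amine freed with pyridine is fast, and gentle warming keeps the waxy material in solution.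

**Step 3**
Reactants: 3 N-methoxy-N-methyltetracosanamide; 4 ethynylmagnesium bromide (0.5 M in THF)
Product: 6 hexacos-1-yn-3-one, via magnesium hemiaminal chelate 5 (not isolated)
Conditions: 4 (3 equiv), THF, 0 → 35 °C; cannulate into 1 M aq NaHSO4/toluene at 0 °C (inverse quench); use 6 promptly
Reagents that add atoms: ethynylmagnesium bromide 4, C#C[Mg]Br
Why: In this Weinreb ketone synthesis the five-membered magnesium chelate 5 (racemic at its transient carbon) survives until the quench, so only one alkynyl group is delivered, and pouring into cold acid protonates the released N,O-dimethylhydroxylamine at once and keeps it from adding to the terminal ynone.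

**Step 4**
Reactants: 6 hexacos-1-yn-3-one; 7 glycine ethyl ester hydrochloride
Product: 9 ethyl N-[(Z)-3-oxohexacos-1-en-1-yl]glycinate, via free glycine ethyl ester 8 (not isolated)
Conditions: 7 (1.1 equiv), Et3N (1.1 equiv), EtOH, then 6 in THF, rt
Reagents that add atoms: glycine ethyl ester hydrochloride 7, Cl.NCC(=O)OCC
Why: Aza-Michael (conjugate) addition of the primary amine to the unhindered terminal ynone, followed by tautomerisation, gives the push–pull enaminone, whose Z geometry is set thermodynamically by the six-membered N–H···O=C hydrogen bond and whose nitrogen is too electron-poor to add to a second ynone.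

**Step 5**
Reactants: 9 ethyl N-[(Z)-3-oxohexacos-1-en-1-yl]glycinate
Product: 11 ethyl 3-tricosyl-1H-pyrrole-2-carboxylate, via hydroxypyrroline aldol adduct 10 (not isolated)
Conditions: NaOEt (2 equiv, freshly made), abs. EtOH/THF (2:1), reflux; AcOH quench at 0 °C
Reagents that add atoms: none
Why: Ethoxide reversibly removes a proton from the glycine CH2 of 9, which is activated by the ester and flanked by nitrogen, and the ester enolate adds to the ketone carbon bearing the tricosyl chain, forming the pyrrole C2–C3 bond and the aldolate of 10. The ring closes in the 5-(enolexo)-exo-trig mode, made possible by the Z enaminone, which holds the NCH2 arm and the carbonyl on the same side of the C=C bond, while any E isomer equilibrates through the push–pull double bond in base. Loss of hydroxide from C3, pushed by the enamine nitrogen, and loss of the C2 proton then give the aromatic 1H-pyrrole, which makes an otherwise reversible addition to a weakly electrophilic vinylogous amide irreversible. The closest known reaction type is the base-induced cyclisation of N-(3-oxoalk-1-enyl)glycine esters to 3-substituted pyrrole-2-carboxylates, an intramolecular Knoevenagel-type aldol condensation, and matching ethoxide to the ethyl ester makes transesterification degenerate. The two stereocentres of 10 form as a mixture and are erased on aromatisation, so no stereocontrol is needed. The selectivity needed is regiochemical (chain on C3, ester on C2, C4 and C5 free) and is fixed by the connectivity of 9, because the only other enolate, at the ketone α-CH2, could reach the ester only through a seven-membered ring and simply returns to 9 by proton exchange.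

**Step 6**
Reactants: 11 ethyl 3-tricosyl-1H-pyrrole-2-carboxylate
Product: 12 (3-tricosyl-1H-pyrrol-2-yl)methanol
Conditions: LiAlH4 (1.5 equiv), THF, 0 °C, TLC control; Na2SO4·10H2O quench at 0 °C, filter, concentrate below 30 °C, use crude at once
Reagents that add atoms: none
Why: Hydride reduction of the ester with LiAlH4 should stop at the aluminium alkoxide of the carbinol at 0 °C, because ionisation of that alkoxide to the azafulvene (the path to the 2-methylpyrrole) needs higher temperature, and the neutral hydrate quench avoids acid-triggered self-condensation at the free C5.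

**Step 7**
Reactants: 12 (3-tricosyl-1H-pyrrol-2-yl)methanol
Product: 13 3-tricosyl-1H-pyrrole-2-carbaldehyde (target)
Conditions: activated MnO2 (15 equiv), CH2Cl2, rt; filter through Celite
Reagents that add atoms: none
Why: Heterogeneous MnO2 oxidation is selective for the benzylic-type pyrrolyl carbinol, runs under neutral conditions that the fragile carbinol tolerates, and stops at the aldehyde, which is stabilised as a vinylogous formamide.

**Compound list**
1 | tetracosanoic acid (lignoceric acid) | CCCCCCCCCCCCCCCCCCCCCCCC(=O)O | starting material
2 | tetracosanoyl chloride | CCCCCCCCCCCCCCCCCCCCCCCC(=O)Cl | intermediate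
3 | N-methoxy-N-methyltetracosanamide | CCCCCCCCCCCCCCCCCCCCCCCC(=O)N(C)OC | intermediate
4 | ethynylmagnesium bromide | C#C[Mg]Br | starting material
5 | bromomagnesium alkoxide of 3-[methoxy(methyl)amino]hexacos-1-yn-3-ol (chelated tetrahedral adduct, racemic, not isolated) | CCCCCCCCCCCCCCCCCCCCCCCC(O[Mg]Br)(C#C)N(C)OC | intermediate
6 | hexacos-1-yn-3-one | CCCCCCCCCCCCCCCCCCCCCCCC(=O)C#C | intermediate
7 | glycine ethyl ester hydrochloride | Cl.NCC(=O)OCC | starting material
8 | glycine ethyl ester (free base, not isolated) | NCC(=O)OCC | intermediate
9 | ethyl N-[(Z)-3-oxohexacos-1-en-1-yl]glycinate | CCCCCCCCCCCCCCCCCCCCCCCC(=O)/C=C\NCC(=O)OCC | intermediate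
10 | ethyl 3-hydroxy-3-tricosyl-2,3-dihydro-1H-pyrrole-2-carboxylate (racemic diastereomer mixture, not isolated) | CCCCCCCCCCCCCCCCCCCCCCCC1(O)C=CNC1C(=O)OCC | intermediate
11 | ethyl 3-tricosyl-1H-pyrrole-2-carboxylate | CCCCCCCCCCCCCCCCCCCCCCCc1cc[nH]c1C(=O)OCC | intermediate
12 | (3-tricosyl-1H-pyrrol-2-yl)methanol | CCCCCCCCCCCCCCCCCCCCCCCc1cc[nH]c1CO | intermediate
13 | 3-tricosyl-1H-pyrrole-2-carbaldehyde | CCCCCCCCCCCCCCCCCCCCCCCc1cc[nH]c1C=O | target

Total step count: 7
Longest linear sequence: 7 steps (1 → 13)

**Three steps most likely to fail**

**Step 5 (ring closure).**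
- Risk: ethoxide may remove the N–H proton rather than a CH2 proton. The resulting delocalised anion would make the ketone carbon too electron-rich to accept the enolate. Retro-aza-Michael cleavage and saponification by the released water could then outrun the closure.
- Fallback (from 3, back at 11): the same C2–C3 aldol bond is made at the saturated oxidation level with a sulfonyl group on nitrogen, so a true ketone is attacked and no N–H is present.
- Weinreb amide 3 is treated with vinylmagnesium bromide in THF, with the same acidic inverse quench, to give hexacos-1-en-3-one F1.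
- Ethyl N-tosylglycinate and DBU in THF add to F1 to give ethyl N-(3-oxohexacosyl)-N-tosylglycinate F2. This closes in the same flask to ethyl 3-hydroxy-1-tosyl-3-tricosylpyrrolidine-2-carboxylate F3.
- POCl3 in pyridine dehydrates F3 to ethyl 1-tosyl-3-tricosyl-2,5-dihydro-1H-pyrrole-2-carboxylate F4.
- NaOEt in EtOH then expels p-toluenesulfinate from F4 with aromatisation to 11.

**Step 6 (ester to carbinol).**
- Risk: the aluminium alkoxide may ionise to an azafulvene that captures hydride, which over-reduces the C2 carbon to a methyl group. The carbinol may also self-condense through its free C5 during work-up or concentration, triggered by acid or heat.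
- Fallback (from 11, back at 13, bypassing 12): a McFadyen–Stevens sequence that never passes through the carbinol oxidation level.
- Hydrazinolysis of 11 (N2H4·H2O, n-BuOH, reflux) gives 3-tricosyl-1H-pyrrole-2-carbohydrazide F5.
- TsCl in pyridine at 0 °C gives N'-(4-methylphenylsulfonyl)-3-tricosyl-1H-pyrrole-2-carbohydrazide F6.
- Brief heating of F6 with Na2CO3 in ethylene glycol at about 160 °C expels sulfinate and nitrogen and should deliver 13 directly.

**Step 3 (terminal ynone).**
- Risk: the amine released on quench may add in conjugate fashion. The unprotected terminal ynone may oligomerise under base on concentration. Conversion may be incomplete because the amide dissolves poorly.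
- Fallback (from 3, back at 9, bypassing isolated 6): the side reaction is used on purpose.
- The Grignard addition is run as before but quenched with aq NH4Cl and stirred at rt, so that the liberated N,O-dimethylhydroxylamine adds to the nascent ynone. This gives (E)-1-[methoxy(methyl)amino]hexacos-1-en-3-one F7, a storable ynone surrogate.
- Warming F7 with 7 and NaOAc in EtOH/THF exchanges the amine by addition–elimination (enaminone transamination), driven by the hydrogen-bonded secondary enaminone, and gives 9.

**Further compounds**
F1 | step 5 | hexacos-1-en-3-one | CCCCCCCCCCCCCCCCCCCCCCCC(=O)C=C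
F2 | step 5 | ethyl N-(3-oxohexacosyl)-N-tosylglycinate | CCCCCCCCCCCCCCCCCCCCCCCC(=O)CCN(CC(=O)OCC)S(=O)(=O)c1ccc(C)cc1
F3 | step 5 | ethyl 3-hydroxy-1-tosyl-3-tricosylpyrrolidine-2-carboxylate (racemic diastereomer mixture) | CCCCCCCCCCCCCCCCCCCCCCCC1(O)CCN(S(=O)(=O)c2ccc(C)cc2)C1C(=O)OCC
F4 | step 5 | ethyl 1-tosyl-3-tricosyl-2,5-dihydro-1H-pyrrole-2-carboxylate (racemic) | CCCCCCCCCCCCCCCCCCCCCCCC1=CCN(S(=O)(=O)c2ccc(C)cc2)C1C(=O)OCC
F5 | step 6 | 3-tricosyl-1H-pyrrole-2-carbohydrazide | CCCCCCCCCCCCCCCCCCCCCCCc1cc[nH]c1C(=O)NN
F6 | step 6 | N'-(4-methylphenylsulfonyl)-3-tricosyl-1H-pyrrole-2-carbohydrazide | CCCCCCCCCCCCCCCCCCCCCCCc1cc[nH]c1C(=O)NNS(=O)(=O)c2ccc(C)cc2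
F7 | step 3 | (E)-1-[methoxy(methyl)amino]hexacos-1-en-3-one | CCCCCCCCCCCCCCCCCCCCCCCC(=O)/C=C/N(C)OC
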